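**Plan**

1. Retrosynthesis (isoflavan numbering: O1, C2–C4, ring A C4a–C8a, ring B C1'–C6'): first the 4'-O-benzyl and 7-O-methyl bonds are cut, then the ring B pyran (O–CMe2 and C3'–CH bonds, from 3-methylbut-2-enal), then the two C–H bonds at C3/C4 (hydrogenation), and last C3=C4 together with O1–C2.
2. Enabling feature: C4 (on C4a) and the formyl carbon on C8 occupy the two positions of ring A ortho to O1, each next to an oxygen-bearing carbon (C5, C7). With O7 methylated, ring A is the mirror-symmetric 2-hydroxy-4,6-dimethoxybenzene-1,3-dicarbaldehyde, so either formyl group can become C4 and the other is the C8 aldehyde with no differentiation.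
3. Forward: this dialdehyde (one formylation) and a 1-arylvinylphosphonium salt carrying ring B (three steps) are joined in the key step. Phenoxide O1 adds to the vinylphosphonium ion, and the ylide formed at C3 closes the pyran ring on the ortho formyl carbon (C3=C4).
4. Then: asymmetric hydrogenation, release of the 2'-hydroxyl, annulation of the dimethylpyran ring of ring B (one free ortho position only), and one BCl3 step that removes the benzyl group and, by chelation to the C8 formyl group, only the 7-O-methyl group.
5. Stereochemistry: the single stereocentre C3 (R) comes from the chiral iridium catalyst in the hydrogenation of C3=C4 (step 6); it is not enolisable and no later step touches it.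

Key step: step 5

Remark on the chemistry: in step 6, L = (4S)-4-tert-butyl-2-[2-(diphenylphosphanyl)phenyl]-4,5-dihydro-1,3-oxazole, cod = cycloocta-1,5-diene, BArF = tetrakis[3,5-bis(trifluoromethyl)phenyl]borate.
Remark on the chemistry: the sense of induction of this catalyst is assumed, not predicted; if a test hydrogenation shows the (3S) product, the enantiomeric ligand is used.

Step 1
Reactants: 1 2-hydroxy-4,6-dimethoxybenzaldehyde
Product: 2 2-hydroxy-4,6-dimethoxybenzene-1,3-dicarbaldehyde
Conditions: MgCl2, Et3N, (CH2O)n, MeCN, reflux; then 1 M HCl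
Reagents that add atoms: paraformaldehyde (as formaldehyde), C=O
Why: Magnesium-mediated ortho-formylation of a phenol (Casnati–Skattebøl reaction): the magnesium phenoxide delivers formaldehyde to the only free ortho carbon and a second formaldehyde oxidises the benzylic alkoxide by hydride transfer, so the new formyl group can only enter next to the hydroxyl and gives the mirror-symmetric dialdehyde.

Step 2
Reactants: 3 1-[4-(benzyloxy)-2-hydroxyphenyl]ethan-1-one
Product: 4 1-[4-(benzyloxy)-2-(methoxymethoxy)phenyl]ethan-1-one
Conditions: MOMCl, i-Pr2NEt, CH2Cl2, 0 °C to rt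
Reagents that add atoms: chloromethyl methyl ether (MOMCl), COCCl
Why: O-alkylation of the chelated phenol with a reactive α-chloro ether (acetal protection); the methoxymethyl group keeps the future 2'-hydroxyl out of the triflation and withstands the bases and the hydrogenation that follow.

Step 3
Reactants: 4 1-[4-(benzyloxy)-2-(methoxymethoxy)phenyl]ethan-1-one
Product: 5 1-[4-(benzyloxy)-2-(methoxymethoxy)phenyl]ethenyl trifluoromethanesulfonate
Conditions: KN(SiMe3)2, THF, −78 °C; then PhNTf2, −78 to 0 °C
Reagents that add atoms: N-phenylbis(trifluoromethanesulfonimide) (PhNTf2), O=S(=O)(N(c1ccccc1)S(=O)(=O)C(F)(F)F)C(F)(F)F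
Why: Enol triflate formation by deprotonation of the methyl ketone and O-sulfonylation of the potassium enolate; the ketone has a single enolisable position, so only the 1-arylvinyl triflate can form.

Step 4
Reactants: 5 1-[4-(benzyloxy)-2-(methoxymethoxy)phenyl]ethenyl trifluoromethanesulfonate
Product: 6 {1-[4-(benzyloxy)-2-(methoxymethoxy)phenyl]ethenyl}triphenylphosphonium trifluoromethanesulfonate
Conditions: PPh3, Pd(PPh3)4 (3 mol%), THF, 65 °C
Reagents that add atoms: triphenylphosphine, c1ccc(cc1)P(c1ccccc1)c1ccccc1
Why: Palladium-catalysed C–P coupling of a vinyl triflate with a triarylphosphine (oxidative addition to zerovalent palladium, then reductive elimination of the phosphonium ion), a known route to vinylphosphonium triflates that installs the activating group for the key step.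

Step 5
Reactants: 2 2-hydroxy-4,6-dimethoxybenzene-1,3-dicarbaldehyde; 6 {1-[4-(benzyloxy)-2-(methoxymethoxy)phenyl]ethenyl}triphenylphosphonium trifluoromethanesulfonate
Product: 8 3-[4-(benzyloxy)-2-(methoxymethoxy)phenyl]-5,7-dimethoxy-2H-chromene-8-carbaldehyde, via phosphorus ylide 7 (not isolated)
Conditions: NaH, DMF, 0 °C; then 6, 70 °C
Reagents that add atoms: none
Why: The sodium phenoxide of 2 adds to the unsubstituted terminus of the vinylphosphonium ion (oxa-Michael addition), which puts O1 on C2 and leaves a phosphorus ylide on the aryl-bearing carbon, the future C3 (compound 7). The ylide carbon then attacks the formyl carbon ortho to O1 and the oxaphosphetane collapses to the C3=C4 double bond and Ph3P=O; the closest known reaction type is the synthesis of 2H-chromenes from salicylaldehydes and vinylphosphonium salts by conjugate addition and intramolecular Wittig olefination. The pyran ring closes in the 6-exo-trig mode (ylide carbon onto the carbonyl carbon), and the ring forces the cis alkene. No stereocentre is formed in this step. The step needs reaction at one formyl group only and no intermolecular olefination: the two formyl groups of 2 are equivalent by its mirror plane and both are ortho to the phenoxide, each molecule carries a single ylide, and closure through a six-membered array should outrun attack on a second molecule, so the untouched formyl group ends up on C8. The phosphonium group, the only activating group used, leaves in the same step as Ph3P=O.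

Step 6
Reactants: 8 3-[4-(benzyloxy)-2-(methoxymethoxy)phenyl]-5,7-dimethoxy-2H-chromene-8-carbaldehyde
Product: 9 (3R)-3-[4-(benzyloxy)-2-(methoxymethoxy)phenyl]-5,7-dimethoxy-3,4-dihydro-2H-chromene-8-carbaldehyde
Conditions: [Ir(cod)(L)]BArF (2 mol%), H2 (50 bar), CH2Cl2, rt
Reagents that add atoms: none
Why: Iridium-catalysed asymmetric hydrogenation of the trisubstituted 3-aryl-2H-chromene alkene, the reaction type used for enantioselective access to isoflavans: the chiral P,N ligand differentiates the two faces of C3=C4 and both hydrogens are delivered to one face, which sets C3 as R, while the aryl aldehyde, the benzyl ether and the acetal are not substrates of this catalyst class.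

Step 7
Reactants: 9 (3R)-3-[4-(benzyloxy)-2-(methoxymethoxy)phenyl]-5,7-dimethoxy-3,4-dihydro-2H-chromene-8-carbaldehyde
Product: 10 (3R)-3-[4-(benzyloxy)-2-hydroxyphenyl]-5,7-dimethoxy-3,4-dihydro-2H-chromene-8-carbaldehyde
Conditions: HCl (3 M in MeOH), rt; then H2O
Reagents that add atoms: none
Why: Acid-catalysed acetal cleavage (transacetalisation of the methoxymethyl ether to methanol) frees the 2'-hydroxyl only after C3=C4 is saturated, so the phenol cannot add to C4, and the benzyl ether, the methyl ethers and the non-enolisable C3 are unaffected.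

Step 8
Reactants: 10 (3R)-3-[4-(benzyloxy)-2-hydroxyphenyl]-5,7-dimethoxy-3,4-dihydro-2H-chromene-8-carbaldehyde
Product: 11 (3R)-3-[5-(benzyloxy)-2,2-dimethyl-2H-chromen-8-yl]-5,7-dimethoxy-3,4-dihydro-2H-chromene-8-carbaldehyde
Conditions: 3-methylbut-2-enal, PhB(OH)2, AcOH, toluene, reflux (Dean–Stark)
Reagents that add atoms: 3-methylbut-2-enal, CC(C)=CC=O
Why: Phenylboronic acid-templated condensation of a phenol with an enal (ortho-specific C-alkylation through the aryl boronate, ortho-quinone methide formation, oxa-6π electrocyclisation); C3' is the only free position ortho to the 2'-hydroxyl, so the 2,2-dimethylpyran ring can form with one regiochemistry only, with its oxygen on C2'.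

Step 9
Reactants: 11 (3R)-3-[5-(benzyloxy)-2,2-dimethyl-2H-chromen-8-yl]-5,7-dimethoxy-3,4-dihydro-2H-chromene-8-carbaldehyde
Product: 12 (3R)-7-hydroxy-3-(5-hydroxy-2,2-dimethyl-2H-chromen-8-yl)-5-methoxy-3,4-dihydro-2H-chromene-8-carbaldehyde
Conditions: BCl3, C6HMe5, CH2Cl2, −78 to −20 °C; then MeOH, aq. NaHCO3
Reagents that add atoms: none
Why: Lewis acid ether cleavage with BCl3: the benzyl ether is cleaved cold with pentamethylbenzene as cation scavenger, and the 7-methoxy group is removed by chelation of boron between O7 and the neighbouring formyl oxygen (ortho-carbonyl-assisted demethylation), while the 5-methoxy group, para to the formyl group and not chelated, should stay.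

**Compound list**

1 | 2-hydroxy-4,6-dimethoxybenzaldehyde | COc1cc(OC)c(C=O)c(O)c1 | starting material
2 | 2-hydroxy-4,6-dimethoxybenzene-1,3-dicarbaldehyde | COc1cc(OC)c(C=O)c(O)c1C=O | intermediate
3 | 1-[4-(benzyloxy)-2-hydroxyphenyl]ethan-1-one | CC(=O)c1ccc(OCc2ccccc2)cc1O | starting material
4 | 1-[4-(benzyloxy)-2-(methoxymethoxy)phenyl]ethan-1-one | CC(=O)c1ccc(OCc2ccccc2)cc1OCOC | intermediate
5 | 1-[4-(benzyloxy)-2-(methoxymethoxy)phenyl]ethenyl trifluoromethanesulfonate | C=C(OS(=O)(=O)C(F)(F)F)c1ccc(OCc2ccccc2)cc1OCOC | intermediate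
6 | {1-[4-(benzyloxy)-2-(methoxymethoxy)phenyl]ethenyl}triphenylphosphonium trifluoromethanesulfonate | C=C(c1ccc(OCc2ccccc2)cc1OCOC)[P+](c1ccccc1)(c1ccccc1)c1ccccc1.[O-]S(=O)(=O)C(F)(F)F | intermediate
7 | 2-{2-[4-(benzyloxy)-2-(methoxymethoxy)phenyl]-2-(triphenyl-λ5-phosphanylidene)ethoxy}-4,6-dimethoxybenzene-1,3-dicarbaldehyde | COc1cc(OC)c(C=O)c(OCC(=P(c2ccccc2)(c2ccccc2)c2ccccc2)c2ccc(OCc3ccccc3)cc2OCOC)c1C=O | intermediate (not isolated)
8 | 3-[4-(benzyloxy)-2-(methoxymethoxy)phenyl]-5,7-dimethoxy-2H-chromene-8-carbaldehyde | COc1cc(OC)c(C=O)c2c1C=C(c1ccc(OCc3ccccc3)cc1OCOC)CO2 | intermediate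
9 | (3R)-3-[4-(benzyloxy)-2-(methoxymethoxy)phenyl]-5,7-dimethoxy-3,4-dihydro-2H-chromene-8-carbaldehyde | COc1cc(OC)c(C=O)c2c1C[C@H](c1ccc(OCc3ccccc3)cc1OCOC)CO2 | intermediate
10 | (3R)-3-[4-(benzyloxy)-2-hydroxyphenyl]-5,7-dimethoxy-3,4-dihydro-2H-chromene-8-carbaldehyde | COc1cc(OC)c(C=O)c2c1C[C@H](c1ccc(OCc3ccccc3)cc1O)CO2 | intermediate
11 | (3R)-3-[5-(benzyloxy)-2,2-dimethyl-2H-chromen-8-yl]-5,7-dimethoxy-3,4-dihydro-2H-chromene-8-carbaldehyde | COc1cc(OC)c(C=O)c2c1C[C@H](c1ccc(OCc3ccccc3)c3c1OC(C)(C)C=C3)CO2 | intermediate
12 | (3R)-7-hydroxy-3-(5-hydroxy-2,2-dimethyl-2H-chromen-8-yl)-5-methoxy-3,4-dihydro-2H-chromene-8-carbaldehyde | COc1cc(O)c(C=O)c2c1C[C@H](c1ccc(O)c3c1OC(C)(C)C=C3)CO2 | target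

**Summary**

Total step count: 9. Longest linear sequence: 8 steps (3 to 12, steps 2 to 9).

Steps most likely to fail:

Step 5. What may go wrong: the hindered, weakly nucleophilic phenoxide adds too slowly to the α-aryl vinylphosphonium ion, and the ylide closes only slowly onto the doubly ortho-substituted formyl group, so hydrolysis of the phosphonium salt and reversal of the conjugate addition take over. Fallback (sets out from 2 and 5, returns at 8): the vinyl triflate 5 is converted by Miyaura borylation (B2pin2, PdCl2(PPh3)2, PPh3, KOPh, toluene, 50 °C) into 2-{1-[4-(benzyloxy)-2-(methoxymethoxy)phenyl]ethenyl}-4,4,5,5-tetramethyl-1,3,2-dioxaborolane F1. F1 is heated with 2 and dibenzylamine (20 mol%) in dioxane at 90 °C. A Petasis-type transfer of the alkenyl group from the phenoxide-bound boronate to the iminium carbon, loss of the amine and oxa-6π electrocyclisation of the resulting ortho-quinone methide should give the same chromene 8, with the carbon–carbon bond made inside a boron ate complex instead of by an ylide.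

Step 6. What may go wrong: the formyl group binds to, or is slowly reduced by, the cationic iridium hydride, which stalls the hydrogenation and erodes the facial selectivity at C3=C4. Fallback (sets out from 8, returns at 10): 8 is first converted with HC(OMe)3 and PPTS in MeOH into 3-[4-(benzyloxy)-2-(methoxymethoxy)phenyl]-8-(dimethoxymethyl)-5,7-dimethoxy-2H-chromene F2, an isoflav-3-ene that carries ether groups only. Hydrogenation under the conditions of step 6 should give (3R)-3-[4-(benzyloxy)-2-(methoxymethoxy)phenyl]-8-(dimethoxymethyl)-5,7-dimethoxy-3,4-dihydro-2H-chromene F3. The acid and aqueous work-up of step 7 then remove the acetal and the methoxymethyl group together to give 10.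

Step 9. What may go wrong: opening or hydrochlorination of the acid-labile 2,2-dimethylpyran ring while the mixture is warmed for the chelation-controlled demethylation. Fallback (sets out from 10, returns at 12): the demethylation is moved in front of the pyran annulation and done with a milder, chelation-specific reagent. MgI2·OEt2 in toluene at 80 °C should cleave only the 7-O-methyl group of 10 and give (3R)-3-[4-(benzyloxy)-2-hydroxyphenyl]-7-hydroxy-5-methoxy-3,4-dihydro-2H-chromene-8-carbaldehyde F4. Annulation with 3-methylbut-2-enal as in step 8, in which the chelated, formyl-deactivated 7-hydroxyl of ring A should stay out, gives (3R)-3-[5-(benzyloxy)-2,2-dimethyl-2H-chromen-8-yl]-7-hydroxy-5-methoxy-3,4-dihydro-2H-chromene-8-carbaldehyde F5. The benzyl ether alone is then cleaved with BCl3 and C6HMe5 at −78 °C, where the pyran ring meets the Lewis acid only briefly and cold, to give 12.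

Further compounds

F1 | step 5 | 2-{1-[4-(benzyloxy)-2-(methoxymethoxy)phenyl]ethenyl}-4,4,5,5-tetramethyl-1,3,2-dioxaborolane | C=C(B1OC(C)(C)C(C)(C)O1)c1ccc(OCc2ccccc2)cc1OCOC
F2 | step 6 | 3-[4-(benzyloxy)-2-(methoxymethoxy)phenyl]-8-(dimethoxymethyl)-5,7-dimethoxy-2H-chromene | COc1cc(OC)c(C(OC)OC)c2c1C=C(c1ccc(OCc3ccccc3)cc1OCOC)CO2
F3 | step 6 | (3R)-3-[4-(benzyloxy)-2-(methoxymethoxy)phenyl]-8-(dimethoxymethyl)-5,7-dimethoxy-3,4-dihydro-2H-chromene | COc1cc(OC)c(C(OC)OC)c2c1C[C@H](c1ccc(OCc3ccccc3)cc1OCOC)CO2
F4 | step 9 | (3R)-3-[4-(benzyloxy)-2-hydroxyphenyl]-7-hydroxy-5-methoxy-3,4-dihydro-2H-chromene-8-carbaldehyde | COc1cc(O)c(C=O)c2c1C[C@H](c1ccc(OCc3ccccc3)cc1O)CO2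
F5 | step 9 | (3R)-3-[5-(benzyloxy)-2,2-dimethyl-2H-chromen-8-yl]-7-hydroxy-5-methoxy-3,4-dihydro-2H-chromene-8-carbaldehyde | COc1cc(O)c(C=O)c2c1C[C@H](c1ccc(OCc3ccccc3)c3c1OC(C)(C)C=C3)CO2
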